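**Retrosynthetic overview**
- Last bond: the C3–acyl bond of the pyridone, made by a light-driven 1,3 O-to-C acyl shift of the 4-O-acyl pyridone (enol ester of the side-chain acid with the 5-aryl-4-hydroxy-2-pyridone core).
- Side-chain acid: C2–C3 bond by stereoinvertive zinc-catalysed coupling of an alkyl Grignard reagent with ethyl O-triflyl-L-lactate (C2 bought as L-lactate).
- C5–C6 bond by nickel-catalysed reductive coupling of (R)-3-bromo-2-methylpropan-1-ol (C4 bought, Roche-ester family) with (E)-2-bromobut-2-ene (alkene geometry bought).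
- Core: Suzuki coupling of 5-bromo-2,4-dimethoxypyridine with (4-hydroxyphenyl)boronic acid, then double O-demethylation.
- Rings: no ring is built; the benzene and pyridine rings are bought, and the pyridine is unmasked to the pyridone before the side chain is attached.

Assumption: the five starting materials, including ethyl O-triflyl-L-lactate, isomerically pure (E)-2-bromobut-2-ene and 5-bromo-2,4-dimethoxypyridine, are taken as catalogue compounds of the stated configuration.

**Route**

Step 1
Reactants: 1 (R)-3-bromo-2-methylpropan-1-ol; 2 (E)-2-bromobut-2-ene (2 equiv)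
Product: 3 (S,E)-2,4-dimethylhex-4-en-1-ol
Conditions: NiBr2(dme) (5 mol%), 4,4'-di-tert-butyl-2,2'-bipyridine (5 mol%), Mn powder (2 equiv), NaI (0.25 equiv), DMPU, 25 °C
Reagents that add atoms: none
Why: Nickel-catalysed reductive cross-electrophile coupling: zerovalent nickel inserts into the alkenyl C–Br bond with retention of the E geometry and then captures the primary alkyl radical formed from 1, so the new C(sp3)–C(sp2) bond forms one carbon away from the untouched methyl-bearing stereocentre bought in 1 (the descriptor changes from R to S only because the CIP priorities change), and the free hydroxyl is tolerated.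

Step 2
Reactants: 3 (S,E)-2,4-dimethylhex-4-en-1-ol
Product: 4 (S,E)-6-chloro-3,5-dimethylhex-2-ene
Conditions: PPh3 (1.3 equiv), CCl4 (3 equiv), CH2Cl2, 40 °C
Reagents that add atoms: carbon tetrachloride, ClC(Cl)(Cl)Cl
Why: Appel reaction: SN2 displacement of the oxyphosphonium at the primary carbon under neutral conditions leaves the stereocentre and the trisubstituted alkene untouched, and gives a chloride whose Grignard reagent carries no bromide that could racemise the triflate in step 3.

Step 3
Reactants: 4 (S,E)-6-chloro-3,5-dimethylhex-2-ene; 5 ethyl (S)-2-{[(trifluoromethyl)sulfonyl]oxy}propanoate (1.2 equiv)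
Product: 7 ethyl (2S,4R,E)-2,4,6-trimethyloct-6-enoate, via Grignard reagent 6 (not isolated)
Conditions: Mg turnings (cat. I2), THF, 65 °C; then added slowly to 5, ZnCl2 (10 mol%), THF, 0 °C
Reagents that add atoms: none
Why: Zinc-catalysed stereospecific C(sp3)–C(sp3) coupling of a Grignard reagent with an α-triflyloxy ester: the triorganozincate formed in the flask displaces triflate by SN2 with clean inversion faster than it adds to the ester, so the (S)-lactate centre bought in 5 becomes the (2S)-methyl centre (same letter after inversion because the priorities change) and C4 is carried through unchanged.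

Step 4
Reactants: 7 ethyl (2S,4R,E)-2,4,6-trimethyloct-6-enoate
Product: 8 (2S,4R,E)-2,4,6-trimethyloct-6-enoic acid
Conditions: LiOH·H2O (3 equiv), THF/MeOH/H2O 3:1:1, 25 °C; then 1 M HCl to pH 3 at 0 °C
Reagents that add atoms: lithium hydroxide, [Li+].[OH-]
Why: Ester saponification: hydroxide attacks the ester carbonyl and the resulting carboxylate does not enolise under these conditions, so C2 is not epimerised.

Step 5
Reactants: 9 5-bromo-2,4-dimethoxypyridine; 10 (4-hydroxyphenyl)boronic acid (1.3 equiv)
Product: 11 4-(4,6-dimethoxypyridin-3-yl)phenol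
Conditions: Pd(dppf)Cl2 (3 mol%), K2CO3 (3 equiv), 1,4-dioxane/H2O 4:1, 90 °C
Reagents that add atoms: none
Why: Suzuki–Miyaura coupling of a heteroaryl bromide; the free phenol (as phenoxide) is tolerated and no stereocentre is involved.

Step 6
Reactants: 11 4-(4,6-dimethoxypyridin-3-yl)phenol
Product: 12 4-hydroxy-5-(4-hydroxyphenyl)pyridin-2(1H)-one
Conditions: 48% aq. HBr, AcOH, 110 °C; then adjusted to pH 5, filtered
Reagents that add atoms: none
Why: Acid-mediated O-demethylation: bromide attacks the methyl groups of the protonated methoxypyridine (SN2), first at the 2-methoxy group to give the pyridone and then at the 4-methoxy group, the phenol being stable to the acid.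

Step 7
Reactants: 8 (2S,4R,E)-2,4,6-trimethyloct-6-enoic acid; 12 4-hydroxy-5-(4-hydroxyphenyl)pyridin-2(1H)-one (1.3 equiv)
Product: 14 5-(4-hydroxyphenyl)-2-oxo-1,2-dihydropyridin-4-yl (2S,4R,E)-2,4,6-trimethyloct-6-enoate, via acid chloride 13 (not isolated)
Conditions: 1-chloro-N,N,2-trimethylprop-1-en-1-amine (1.0 equiv), CH2Cl2, 0 to 25 °C; then added to 12 premixed with iPr2NEt (1.3 equiv), DMF, −20 to 0 °C; pH 5 work-up, rapid silica filtration
Reagents that add atoms: none
Why: Acid chloride formation with the neutral α-chloroenamine reagent (no HCl, no free ketene-forming base) followed by O-acylation of the only anion present, the 4-oxido-pyridone (a vinylogous carboxylic acid, pKa about 6, against about 10 for the phenol), so the enol ester forms at O4 without touching C2 or the phenol.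

Step 8
Reactants: 14 5-(4-hydroxyphenyl)-2-oxo-1,2-dihydropyridin-4-yl (2S,4R,E)-2,4,6-trimethyloct-6-enoate
Product: 16 target, via keto tautomer 15 (not isolated)
Conditions: hν (300–310 nm, Pyrex filter, thin-film flow coil), N2-sparged dry MeCN (2 mM), 20 °C
Reagents that add atoms: none
Why: Proposed new method: a photo-Fries-type 1,3 O-to-C acyl shift on a 4-acyloxy-2-pyridone, not yet shown for this ring system; exciting the 5-aryl-2-pyridone chromophore leads to homolysis of the enol-ester C(O)–O bond and a caged singlet pair of acyl radical and pyridon-4-yloxyl radical, whose carbon spin density sits at C3 (C5 is blocked by the aryl group), so in-cage recombination forms the C3–acyl bond and enolisation gives the hydrogen-bonded product, which is photostable through excited-state proton transfer; the acyl σ-radical keeps its α-stereocentre and recombines (above 10^9 s-1) far faster than it loses CO (about 10^4–10^5 s-1), and the isolated alkene does not absorb at this wavelength; the closest known reaction types are the photo-Fries rearrangement of aryl esters and the photochemical 1,3-acyl shift of enol esters to 1,3-dicarbonyl compounds.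

**Compound list**

1 | (R)-3-bromo-2-methylpropan-1-ol | BrC[C@H](C)CO | starting material
2 | (E)-2-bromobut-2-ene | C/C=C(\C)Br | starting material
3 | (S,E)-2,4-dimethylhex-4-en-1-ol | C/C=C(\C)C[C@H](C)CO | intermediate
4 | (S,E)-6-chloro-3,5-dimethylhex-2-ene | C/C=C(\C)C[C@H](C)CCl | intermediate
5 | ethyl (S)-2-{[(trifluoromethyl)sulfonyl]oxy}propanoate | CCOC(=O)[C@H](C)OS(=O)(=O)C(F)(F)F | starting material
6 | [(S,E)-2,4-dimethylhex-4-en-1-yl]magnesium chloride | C/C=C(\C)C[C@H](C)C[Mg]Cl | intermediate
7 | ethyl (2S,4R,E)-2,4,6-trimethyloct-6-enoate | C/C=C(\C)C[C@H](C)C[C@H](C)C(=O)OCC | intermediate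
8 | (2S,4R,E)-2,4,6-trimethyloct-6-enoic acid | C/C=C(\C)C[C@H](C)C[C@H](C)C(=O)O | intermediate
9 | 5-bromo-2,4-dimethoxypyridine | COc1cc(OC)c(Br)cn1 | starting material
10 | (4-hydroxyphenyl)boronic acid | OB(O)c1ccc(O)cc1 | starting material
11 | 4-(4,6-dimethoxypyridin-3-yl)phenol | COc1cc(OC)c(-c2ccc(O)cc2)cn1 | intermediate
12 | 4-hydroxy-5-(4-hydroxyphenyl)pyridin-2(1H)-one | O=c1cc(O)c(-c2ccc(O)cc2)c[nH]1 | intermediate
13 | (2S,4R,E)-2,4,6-trimethyloct-6-enoyl chloride | C/C=C(\C)C[C@H](C)C[C@H](C)C(=O)Cl | intermediate
14 | 5-(4-hydroxyphenyl)-2-oxo-1,2-dihydropyridin-4-yl (2S,4R,E)-2,4,6-trimethyloct-6-enoate | C/C=C(\C)C[C@H](C)C[C@H](C)C(=O)Oc1cc(=O)[nH]cc1-c1ccc(O)cc1 | intermediate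
15 | 5-(4-hydroxyphenyl)-3-[(2S,4R,E)-2,4,6-trimethyloct-6-enoyl]pyridine-2,4(1H,3H)-dione (transient, ring C3 unassigned) | C/C=C(\C)C[C@H](C)C[C@H](C)C(=O)C1C(=O)NC=C(-c2ccc(O)cc2)C1=O | intermediate
16 | 4-hydroxy-5-(4-hydroxyphenyl)-3-[(2S,4R,E)-2,4,6-trimethyloct-6-enoyl]pyridin-2(1H)-one | C/C=C(\C)C[C@H](C)C[C@H](C)C(=O)c1c(O)c(-c2ccc(O)cc2)c[nH]c1=O | target

**Step count and risks**

Total steps: 8. Longest linear sequence: 6 (steps 1, 2, 3, 4, 7, 8).

Most likely to fail:

1. Step 8 (the proposed new photochemical acyl shift). Possible failures are [4+4] photodimerisation or 4π ring closure of the pyridone, cage escape returning 12, and inner-filter slowing as the product accumulates. Dilution, the 300–310 nm window and a thin-film flow coil are the built-in counters. Fallback with known chemistry: setting out from 14, the established nucleophile-catalysed thermal O-to-C acyl migration of 4-acyloxy pyridones and pyranones is used (4-(dimethylamino)pyridine 1.2 equiv, Et3N, toluene, 60–80 °C). It runs through the ion pair 1-[(2S,4R,E)-2,4,6-trimethyloct-6-enoyl]-4-(dimethylamino)pyridinium 5-(4-hydroxyphenyl)-2-oxo-1,2-dihydropyridin-4-olate F1, whose C3 attacks the acylpyridinium, and comes back to the route at 16. The C2 configuration should be checked after this ionic variant.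

2. Step 7 (site-selective O-acylation and handling of the activated enol ester). Possible failures are acylation of the phenol, double acylation, or hydrolysis of 14 on silica. Fallback: setting out from 12, both acidic oxygens are silylated (TBSCl 2.2 equiv, imidazole, DMF) to give 4-[(tert-butyldimethylsilyl)oxy]-5-{4-[(tert-butyldimethylsilyl)oxy]phenyl}pyridin-2(1H)-one F2. The labile silyl group on the vinylogous-acid oxygen is then removed with aqueous citric acid in THF to give 5-{4-[(tert-butyldimethylsilyl)oxy]phenyl}-4-hydroxypyridin-2(1H)-one F3, which has only one acylable hydroxyl. Acylation with 13 under the step 7 conditions gives 5-{4-[(tert-butyldimethylsilyl)oxy]phenyl}-2-oxo-1,2-dihydropyridin-4-yl (2S,4R,E)-2,4,6-trimethyloct-6-enoate F4, and HF·pyridine in THF at 0 °C removes the aryl silyl ether to come back to the route at 14.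

3. Step 1 (reductive cross-electrophile coupling with a hindered, volatile alkenyl bromide). Possible failures are homocoupling, low conversion or partial loss of alkene geometry. Fallback: setting out from 1, the alcohol is silylated (TBSCl, imidazole, CH2Cl2) to (R)-(3-bromo-2-methylpropoxy)(tert-butyl)dimethylsilane F5. Zinc dust (cat. I2, DMA, 70 °C) inserts to give {(R)-3-[(tert-butyldimethylsilyl)oxy]-2-methylpropyl}zinc bromide F6, which is used directly. Negishi coupling with 2 (Pd(PPh3)4 5 mol%, THF/DMA, 50 °C, retention of alkene geometry) gives tert-butyl{[(2S,4E)-2,4-dimethylhex-4-en-1-yl]oxy}dimethylsilane F7, and tetrabutylammonium fluoride in THF comes back to the route at 3.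

Further compounds
F1 | step 8 | 1-[(2S,4R,E)-2,4,6-trimethyloct-6-enoyl]-4-(dimethylamino)pyridinium 5-(4-hydroxyphenyl)-2-oxo-1,2-dihydropyridin-4-olate | C/C=C(\C)C[C@H](C)C[C@H](C)C(=O)[n+]1ccc(N(C)C)cc1.[O-]c1cc(=O)[nH]cc1-c1ccc(O)cc1
F2 | step 7 | 4-[(tert-butyldimethylsilyl)oxy]-5-{4-[(tert-butyldimethylsilyl)oxy]phenyl}pyridin-2(1H)-one | CC(C)(C)[Si](C)(C)Oc1ccc(cc1)-c1c[nH]c(=O)cc1O[Si](C)(C)C(C)(C)C
F3 | step 7 | 5-{4-[(tert-butyldimethylsilyl)oxy]phenyl}-4-hydroxypyridin-2(1H)-one | CC(C)(C)[Si](C)(C)Oc1ccc(cc1)-c1c[nH]c(=O)cc1O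
F4 | step 7 | 5-{4-[(tert-butyldimethylsilyl)oxy]phenyl}-2-oxo-1,2-dihydropyridin-4-yl (2S,4R,E)-2,4,6-trimethyloct-6-enoate | C/C=C(\C)C[C@H](C)C[C@H](C)C(=O)Oc1cc(=O)[nH]cc1-c1ccc(O[Si](C)(C)C(C)(C)C)cc1
F5 | step 1 | (R)-(3-bromo-2-methylpropoxy)(tert-butyl)dimethylsilane | BrC[C@H](C)CO[Si](C)(C)C(C)(C)C
F6 | step 1 | {(R)-3-[(tert-butyldimethylsilyl)oxy]-2-methylpropyl}zinc bromide | Br[Zn]C[C@H](C)CO[Si](C)(C)C(C)(C)C
F7 | step 1 | tert-butyl{[(2S,4E)-2,4-dimethylhex-4-en-1-yl]oxy}dimethylsilane | C/C=C(\C)C[C@H](C)CO[Si](C)(C)C(C)(C)C
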